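## Retrosynthetic overview
1. Target 15 ⇒ tris-MOM ether 14; global deprotection comes last.
2. The (R)-carbinol of 14 ⇒ Sharpless kinetic resolution of the racemic allylic alcohol 13.
3. C2'–C3' bond of 13 ⇒ Nozaki–Hiyama–Kishi coupling of arylacetaldehyde 7 with vinyl triflate 10 (from sulcatone 8).
4. Aldehyde 7 ⇒ ozonolysis of C-allyl arene 4 ⇒ MOM protection and C-allylation of commercial 2,4,6-trihydroxybenzophenone 1.
5. No ring is formed in the route; both benzene rings are bought intact in 1.

Assumption: the target is the (R)-carbinol (CIP order OH > C(=CH2) > CH2Ar > H), and 1, 8 and all reagents named below are taken as commercial.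

## Route

Step 1
Reactants: 1 phenyl(2,4,6-trihydroxyphenyl)methanone
Product: 2 (3-allyl-2,4,6-trihydroxyphenyl)(phenyl)methanone
Conditions: allyl bromide (0.9 equiv), DBU (1.0 equiv), THF, 0 °C → rt
Reagents that add atoms: allyl bromide, C=CCBr
Why: Base-mediated C-allylation (SN2) of the ambident acylphloroglucinol phenoxide, whose soft ring carbon attacks at the only free positions (C3 and C5, equivalent) and re-aromatises, with sub-stoichiometric bromide limiting O- and bis-allylation.

Step 2
Reactants: 2 (3-allyl-2,4,6-trihydroxyphenyl)(phenyl)methanone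
Product: 4 [3-allyl-2,4,6-tris(methoxymethoxy)phenyl](phenyl)methanone, via trisodium triphenoxide 3 (not isolated)
Conditions: NaH (3.6 equiv), DMF, 0 °C; then MOMCl (3.6 equiv), 0 °C → rt
Reagents that add atoms: chloromethyl methyl ether (MOMCl), COCCl
Why: Williamson-type O-alkylation of the hard phenoxide oxygens by the hard electrophile MOMCl masks all three acidic OH groups, which organochromium chemistry would not tolerate.

Step 3
Reactants: 4 [3-allyl-2,4,6-tris(methoxymethoxy)phenyl](phenyl)methanone
Product: 7 2-[3-benzoyl-2,4,6-tris(methoxymethoxy)phenyl]acetaldehyde, via primary ozonide 5 (not isolated), via secondary ozonide 6 (not isolated)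
Conditions: O3, CH2Cl2, −78 °C (Sudan Red 7B end point); then PPh3, −78 °C → rt; used crude
Reagents that add atoms: ozone, [O-][O+]=O
Why: Ozonolysis (1,3-dipolar cycloaddition, then Criegee rearrangement) of the only alkene gives the ozonide, which PPh3 reduces to the aldehyde without over-oxidation while the protected arene survives at −78 °C.

Step 4
Reactants: 8 6-methylhept-5-en-2-one
Product: 10 6-methylhepta-1,5-dien-2-yl trifluoromethanesulfonate, via lithium enolate 9 (not isolated)
Conditions: LDA (commercial solution, 1.05 equiv), THF, −78 °C; then PhNTf2, −78 → 0 °C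
Reagents that add atoms: N-phenylbis(trifluoromethanesulfonimide) (PhNTf2), O=S(=O)(N(c1ccccc1)S(=O)(=O)C(F)(F)F)C(F)(F)F
Why: Kinetic enolisation at the methyl group by the bulky amide base, then O-sulfonylation of the enolate, gives the 1-alken-2-yl triflate regioselectively.

Step 5
Reactants: 7 2-[3-benzoyl-2,4,6-tris(methoxymethoxy)phenyl]acetaldehyde; 10 6-methylhepta-1,5-dien-2-yl trifluoromethanesulfonate (1.5 equiv)
Product: 13 rac-[3-(2-hydroxy-7-methyl-3-methylideneoct-6-en-1-yl)-2,4,6-tris(methoxymethoxy)phenyl](phenyl)methanone, via alkenylchromium(III) dichloride 11 (not isolated), via chromium(III) alkoxide 12 (not isolated)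
Conditions: CrCl2 (4 equiv), NiCl2 (2 mol %), degassed DMF, rt; aqueous work-up
Reagents that add atoms: none
Why: Nozaki–Hiyama–Kishi coupling, in which Ni(0) inserts into the vinyl triflate and transmetalation gives a non-basic alkenylchromium that adds to the enolisable aldehyde but not to the hindered diaryl ketone, forming the carbinol centre as a racemate.

Step 6
Reactants: 13 rac-[3-(2-hydroxy-7-methyl-3-methylideneoct-6-en-1-yl)-2,4,6-tris(methoxymethoxy)phenyl](phenyl)methanone
Product: 14 {3-[(2R)-2-hydroxy-7-methyl-3-methylideneoct-6-en-1-yl]-2,4,6-tris(methoxymethoxy)phenyl}(phenyl)methanone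
Conditions: Ti(OiPr)4 (0.2 equiv), L-(+)-DIPT (0.3 equiv), t-BuOOH (0.6 equiv, decane), 4 Å MS, CH2Cl2, −20 °C; stopped at 55–60% conversion
Reagents that add atoms: none
Why: Sharpless kinetic resolution, in which the Ti/L-(+)-DIPT catalyst epoxidises the (S)-allylic alcohol much faster (krel is typically >50 for 2-substituted 1-alken-3-ols), so unreacted (R)-14 is recovered in high ee and the isolated trisubstituted alkene is untouched.

Step 7
Reactants: 14 {3-[(2R)-2-hydroxy-7-methyl-3-methylideneoct-6-en-1-yl]-2,4,6-tris(methoxymethoxy)phenyl}(phenyl)methanone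
Product: 15 {3-[(2R)-2-hydroxy-7-methyl-3-methylideneoct-6-en-1-yl]-2,4,6-trihydroxyphenyl}(phenyl)methanone
Conditions: HCl (1.25 M in MeOH), 0 °C → rt, monitored; NaHCO3 quench
Reagents that add atoms: none
Why: Acid-catalysed acetal solvolysis (transacetalisation to methanol) removes the three aryl MOM groups under conditions mild enough not to ionise the allylic carbinol, so the (R)-centre is not touched.

## Compound list
1 | phenyl(2,4,6-trihydroxyphenyl)methanone (2,4,6-trihydroxybenzophenone) | O=C(c1ccccc1)c1c(O)cc(O)cc1O | starting material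
2 | (3-allyl-2,4,6-trihydroxyphenyl)(phenyl)methanone | C=CCc1c(O)cc(O)c(C(=O)c2ccccc2)c1O | intermediate
3 | trisodium triphenoxide of 2 (not isolated) | C=CCc1c([O-])cc([O-])c(C(=O)c2ccccc2)c1[O-].[Na+].[Na+].[Na+] | intermediate
4 | [3-allyl-2,4,6-tris(methoxymethoxy)phenyl](phenyl)methanone | C=CCc1c(OCOC)cc(OCOC)c(C(=O)c2ccccc2)c1OCOC | intermediate
5 | primary ozonide of 4, phenyl{2,4,6-tris(methoxymethoxy)-3-[(1,2,3-trioxolan-4-yl)methyl]phenyl}methanone (not isolated) | COCOc1cc(OCOC)c(C(=O)c2ccccc2)c(OCOC)c1CC3COOO3 | intermediate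
6 | secondary ozonide of 4, phenyl{2,4,6-tris(methoxymethoxy)-3-[(1,2,4-trioxolan-3-yl)methyl]phenyl}methanone (not isolated) | COCOc1cc(OCOC)c(C(=O)c2ccccc2)c(OCOC)c1CC3OCOO3 | intermediate
7 | 2-[3-benzoyl-2,4,6-tris(methoxymethoxy)phenyl]acetaldehyde | O=CCc1c(OCOC)cc(OCOC)c(C(=O)c2ccccc2)c1OCOC | intermediate
8 | 6-methylhept-5-en-2-one (sulcatone) | CC(=O)CCC=C(C)C | starting material
9 | lithium 6-methylhepta-1,5-dien-2-olate (not isolated) | C=C([O-])CCC=C(C)C.[Li+] | intermediate
10 | 6-methylhepta-1,5-dien-2-yl trifluoromethanesulfonate | C=C(OS(=O)(=O)C(F)(F)F)CCC=C(C)C | intermediate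
11 | dichloro(6-methylhepta-1,5-dien-2-yl)chromium(III) (not isolated) | C=C([Cr](Cl)Cl)CCC=C(C)C | intermediate
12 | dichlorochromium(III) alkoxide of 13 (not isolated) | C=C(CCC=C(C)C)C(O[Cr](Cl)Cl)Cc1c(OCOC)cc(OCOC)c(C(=O)c2ccccc2)c1OCOC | intermediate
13 | rac-[3-(2-hydroxy-7-methyl-3-methylideneoct-6-en-1-yl)-2,4,6-tris(methoxymethoxy)phenyl](phenyl)methanone | C=C(CCC=C(C)C)C(O)Cc1c(OCOC)cc(OCOC)c(C(=O)c2ccccc2)c1OCOC | intermediate
14 | {3-[(2R)-2-hydroxy-7-methyl-3-methylideneoct-6-en-1-yl]-2,4,6-tris(methoxymethoxy)phenyl}(phenyl)methanone | C=C(CCC=C(C)C)[C@H](O)Cc1c(OCOC)cc(OCOC)c(C(=O)c2ccccc2)c1OCOC | intermediate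
15 | {3-[(2R)-2-hydroxy-7-methyl-3-methylideneoct-6-en-1-yl]-2,4,6-trihydroxyphenyl}(phenyl)methanone | C=C(CCC=C(C)C)[C@H](O)Cc1c(O)cc(O)c(C(=O)c2ccccc2)c1O | target

## Step count and risks
Total step count: 7. Longest linear sequence: 6 (steps 1, 2, 3, 5, 6, 7 from 1); the side branch is step 4 from 8.

The three steps most likely to fail:

Step 1 (direct C-allylation). O-allylation, bis-allylation and geminal dialkylation compete, so the yield is expected to be only 35–45%. The fallback sets out from 1 and comes back at 2. The most acidic, non-chelated 4-OH is O-allylated (allyl bromide 1.0 equiv, K2CO3, acetone, rt) to give (4-allyloxy-2,6-dihydroxyphenyl)(phenyl)methanone F1. Aromatic Claisen rearrangement of this ether (PhNEt2, 190 °C) delivers the allyl group to the ortho carbon (C3 and C5 are equivalent) and so gives 2.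

Step 6 (kinetic resolution). The yield is capped at 50%, and the MOM and ketone oxygens could bind titanium and erode the rate ratio. The fallback sets out from 13 and comes back at 14. Dess–Martin oxidation (NaHCO3, CH2Cl2, 0 °C) gives the enone [2,4,6-tris(methoxymethoxy)-3-(7-methyl-3-methylidene-2-oxooct-6-en-1-yl)phenyl](phenyl)methanone F2. Corey–Bakshi–Shibata reduction with (S)-Me-CBS (0.2 equiv) and catecholborane (toluene, −78 °C) then delivers hydride to the face that gives the (R)-alcohol, with the α-branched alkenyl group as the large substituent and CH2Ar as the small one. This forms the borate 2-({(2R)-1-[3-benzoyl-2,4,6-tris(methoxymethoxy)phenyl]-7-methyl-3-methylideneoct-6-en-2-yl}oxy)-1,3,2-benzodioxaborole F3, which aqueous NaOH work-up hydrolyses to 14 with all material carried through.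

Step 7 (acidic MOM removal). The free ortho-phenols can add to the protonated 1,1-disubstituted alkene to give a chromanol, HCl/MeOH can add across the trisubstituted alkene, and the allylic carbinol can ionise. The fallback sets out from 14 and comes back at 15 without any Brønsted acid. TESOTf/2,2′-bipyridyl (CH2Cl2, 0 °C → rt) converts the three aryl MOM ethers directly into aryl TES ethers and silylates the carbinol, giving {2,4,6-tris(triethylsilyloxy)-3-[(2R)-7-methyl-3-methylidene-2-(triethylsilyloxy)oct-6-en-1-yl]phenyl}(phenyl)methanone F4. Buffered fluoride (TBAF/AcOH, THF, 0 °C) then cleaves all four Si–O bonds to give 15.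

## Further compounds
F1 | step 1 | (4-allyloxy-2,6-dihydroxyphenyl)(phenyl)methanone | C=CCOc1cc(O)c(C(=O)c2ccccc2)c(O)c1
F2 | step 6 | [2,4,6-tris(methoxymethoxy)-3-(7-methyl-3-methylidene-2-oxooct-6-en-1-yl)phenyl](phenyl)methanone | C=C(CCC=C(C)C)C(=O)Cc1c(OCOC)cc(OCOC)c(C(=O)c2ccccc2)c1OCOC
F3 | step 6 | 2-({(2R)-1-[3-benzoyl-2,4,6-tris(methoxymethoxy)phenyl]-7-methyl-3-methylideneoct-6-en-2-yl}oxy)-1,3,2-benzodioxaborole | C=C(CCC=C(C)C)[C@H](OB3Oc4ccccc4O3)Cc1c(OCOC)cc(OCOC)c(C(=O)c2ccccc2)c1OCOC
F4 | step 7 | {2,4,6-tris(triethylsilyloxy)-3-[(2R)-7-methyl-3-methylidene-2-(triethylsilyloxy)oct-6-en-1-yl]phenyl}(phenyl)methanone | C=C(CCC=C(C)C)[C@H](O[Si](CC)(CC)CC)Cc1c(O[Si](CC)(CC)CC)cc(O[Si](CC)(CC)CC)c(C(=O)c2ccccc2)c1O[Si](CC)(CC)CC
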